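**Retrosynthetic overview**
1. Target 20 ⇒ methoxy peroxyketal 18. The C3 methyl goes on last, by axial delivery to a bicyclic peroxycarbenium ion, so the rigid ring fixes C3 rather than a planar acyclic centre.
2. 18 ⇒ butenolide-alkene 15 through the key C–O disconnections: C7a–O1 (intramolecular peroxy-Michael addition) and C3–O2 (carbonyl oxide from ozonolysis, trapped by MeOH).
3. 15 ⇒ dioxolanone 11 by Z-olefination and C–O lactonisation of a masked α-hydroxy aldehyde.
4. 11 ⇒ (S)-lactic acid, pivalaldehyde and 2,3-dibromopropene (Seebach alkylation sets C4a), plus 10-phenyldecylzinc bromide (Negishi coupling) made from PhMgBr and 1,10-dibromodecane.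
5. Ring order: temporary dioxolanone → butenolide (ring B) → 1,2-dioxane (ring A).

Assumption: locants follow furo[3,2-c][1,2]dioxin numbering (O1–O2–C3–C4–C4a–O5–C6(=O)–C7–C7a). The given SMILES then reads (3R,4aR,7aR), cis-fused, with the C3 methyl on the same face of the dioxane as O5.

**Step 1**
Reactants: 1 phenylmagnesium bromide; 2 1,10-dibromodecane
Product: 3 (10-bromodecyl)benzene
Conditions: FeCl3 (5 mol %), TMEDA (1.2 equiv), THF, 0 °C, slow addition of 1 to 2 (3 equiv)
Reagents that add atoms: none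
Why: This is an iron-catalysed Kumada-type sp2–sp3 coupling of an aryl Grignard reagent with a primary alkyl bromide, and the threefold excess of the symmetrical dibromide limits double arylation (the surplus is distilled off).

**Step 2**
Reactants: 4 (S)-lactic acid; 5 pivalaldehyde
Product: 6 (2S,5S)-2-tert-butyl-5-methyl-1,3-dioxolan-4-one (cis)
Conditions: TsOH·H2O (cat.), pentane, reflux, Dean–Stark; recrystallise from pentane–Et2O at −78 °C
Reagents that add atoms: none
Why: Acid-catalysed acetalisation is the first stage of Seebach self-regeneration of stereocentres, and the major cis acetal crystallises pure, so the lactate configuration is stored in the new acetal centre C2.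

**Step 3**
Reactants: 6 (2S,5S)-2-tert-butyl-5-methyl-1,3-dioxolan-4-one; 7 2,3-dibromoprop-1-ene
Product: 9 (2S,5R)-5-(2-bromoprop-2-en-1-yl)-2-tert-butyl-5-methyl-1,3-dioxolan-4-one, via lithium enolate 8 (not isolated)
Conditions: LDA (1.05 equiv), THF, −78 °C; then 7 (1.5 equiv), −78 to −30 °C
Reagents that add atoms: none
Why: In this Seebach enolate alkylation the allylic bromide attacks the planar enolate on the face anti to the tert-butyl group, which sets the quaternary centre (future C4a, R) with high diastereoselectivity.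

**Step 4**
Reactants: 3 (10-bromodecyl)benzene; 9 (2S,5R)-5-(2-bromoprop-2-en-1-yl)-2-tert-butyl-5-methyl-1,3-dioxolan-4-one
Product: 11 (2S,5R)-2-tert-butyl-5-methyl-5-(2-methylidene-12-phenyldodecyl)-1,3-dioxolan-4-one, via 10-phenyldecylzinc bromide 10 (not isolated)
Conditions: 3, Zn dust (1.5 equiv), LiCl (1.5 equiv), THF, 50 °C; then 9, PdCl2(dppf) (3 mol %), THF, 40 °C
Reagents that add atoms: none
Why: This is a Negishi sp3–sp2 coupling in which the primary alkylzinc tolerates the acetal-lactone, dppf suppresses β-hydride elimination, and no stereocentre is touched.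

**Step 5**
Reactants: 11 (2S,5R)-2-tert-butyl-5-methyl-5-(2-methylidene-12-phenyldodecyl)-1,3-dioxolan-4-one; 12 ethyl 2-(diphenoxyphosphoryl)acetate
Product: 15 (5R)-5-methyl-5-(2-methylidene-12-phenyldodecyl)furan-2(5H)-one, via aluminium lactolate 13 (not isolated), via Z-hydroxy enoate 14 (not isolated)
Conditions: i-Bu2AlH (1.1 equiv), CH2Cl2, −78 °C; then 12 (2.5 equiv)/NaH (2.4 equiv) in THF, −78 °C to rt; aq. potassium sodium tartrate
Reagents that add atoms: none
Why: In this one-pot partial reduction and Ando Z-selective Horner–Wadsworth–Emmons olefination, the lactolate opens to the masked α-oxy aldehyde, the hemiacetal arm loses pivalaldehyde, the tertiary alkoxide lactonises onto the cis ester, and the quaternary centre cannot epimerise.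

**Step 6**
Reactants: 15 (5R)-5-methyl-5-(2-methylidene-12-phenyldodecyl)furan-2(5H)-one
Product: 18 (4aR,7aR)-3-methoxy-4a-methyl-3-(10-phenyldecyl)tetrahydrofuro[3,2-c][1,2]dioxin-6(3H)-one (cis-fused, both C3 epimers), via carbonyl oxide 16 (not isolated), via hydroperoxy ketal 17 (not isolated)
Conditions: O3, CH2Cl2–MeOH 4:1, −78 °C (Sudan Red 7B end point), N2 purge, concentrate at 0 °C; Et2NH (0.3 equiv), CF3CH2OH, rt
Reagents that add atoms: ozone, [O-][O+]=O; methanol, CO
Why: Criegee ozonolysis of the electron-rich 1,1-disubstituted alkene puts the carbonyl oxide on the disubstituted carbon, MeOH traps it as the α-methoxy hydroperoxide (C3–O2), and an amine-catalysed 6-exo-trig peroxy-Michael addition forms C7a–O1 on the butenolide face carrying the tether, which sets C7a (R) and the cis fusion.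

**Step 7**
Reactants: 18 (4aR,7aR)-3-methoxy-4a-methyl-3-(10-phenyldecyl)tetrahydrofuro[3,2-c][1,2]dioxin-6(3H)-one
Product: 20 (3R,4aR,7aR)-3,4a-dimethyl-3-(10-phenyldecyl)tetrahydrofuro[3,2-c][1,2]dioxin-6(3H)-one (target), via peroxycarbenium ion 19 (not isolated)
Conditions: AlMe3 (4 equiv, 2 M in toluene), CH2Cl2, −78 to −20 °C; aq. potassium sodium tartrate
Reagents that add atoms: trimethylaluminium, C[Al](C)C
Why: Proposed new method: methyl transfer from an organoaluminium reagent to a cyclic peroxycarbenium ion; AlMe3 binds the most basic oxygen (the exocyclic OMe) and ionises both ketal epimers of 18 to the single cation 19, which should adopt the half-chair with the C4a–O5 bond pseudoaxial (through-space stabilisation of the cation) and the C4a methyl pseudoequatorial, so that axial attack leading directly to the chair comes from the face syn to O5 and gives axial CH3 and equatorial chain, i.e. (3R), whereas the other face needs a twist-boat or a 1,3-diaxial clash with an axial C4a methyl; the closest known reactions are Lewis-acid substitution of 3-alkoxy-1,2-dioxanes and 1,2-dioxolanes by allylsilanes and silyl enol ethers through peroxycarbenium ions, and axial AlMe3 methylation of cyclic ketals and anomeric fluorides, which leaves the O–O bond of artemisinin-type trioxanes intact at low temperature.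

**Compound list**
1 | phenylmagnesium bromide | Br[Mg]c1ccccc1 | starting material
2 | 1,10-dibromodecane | BrCCCCCCCCCCBr | starting material
3 | (10-bromodecyl)benzene | BrCCCCCCCCCCc1ccccc1 | intermediate
4 | (S)-lactic acid | C[C@H](O)C(=O)O | starting material
5 | pivalaldehyde | CC(C)(C)C=O | starting material
6 | (2S,5S)-2-tert-butyl-5-methyl-1,3-dioxolan-4-one | C[C@@H]1O[C@H](C(C)(C)C)OC1=O | intermediate
7 | 2,3-dibromoprop-1-ene | BrCC(Br)=C | starting material
8 | lithium (2S)-2-tert-butyl-5-methyl-1,3-dioxol-4-olate (enolate of 6) | CC1=C(O[Li])O[C@@H](C(C)(C)C)O1 | intermediate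
9 | (2S,5R)-5-(2-bromoprop-2-en-1-yl)-2-tert-butyl-5-methyl-1,3-dioxolan-4-one | C=C(Br)C[C@@]1(C)O[C@H](C(C)(C)C)OC1=O | intermediate
10 | 10-phenyldecylzinc bromide | Br[Zn]CCCCCCCCCCc1ccccc1 | intermediate
11 | (2S,5R)-2-tert-butyl-5-methyl-5-(2-methylidene-12-phenyldodecyl)-1,3-dioxolan-4-one | C=C(CCCCCCCCCCc1ccccc1)C[C@@]1(C)O[C@H](C(C)(C)C)OC1=O | intermediate
12 | ethyl 2-(diphenoxyphosphoryl)acetate | CCOC(=O)CP(=O)(Oc1ccccc1)Oc1ccccc1 | starting material
13 | diisobutylaluminium lactolate of 11 (C4 epimers of the dioxolane) | C=C(CCCCCCCCCCc1ccccc1)C[C@@]1(C)O[C@H](C(C)(C)C)OC1O[Al](CC(C)C)CC(C)C | intermediate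
14 | ethyl (2Z,4R)-4-hydroxy-4-methyl-6-methylidene-16-phenylhexadec-2-enoate | CCOC(=O)/C=C\[C@](C)(O)CC(=C)CCCCCCCCCCc1ccccc1 | intermediate
15 | (5R)-5-methyl-5-(2-methylidene-12-phenyldodecyl)furan-2(5H)-one | C=C(CCCCCCCCCCc1ccccc1)C[C@]1(C)C=CC(=O)O1 | intermediate
16 | carbonyl oxide at the side-chain C2 of (5R)-5-methyl-5-(2-oxo-12-phenyldodecyl)furan-2(5H)-one | [O-][O+]=C(CCCCCCCCCCc1ccccc1)C[C@]1(C)C=CC(=O)O1 | intermediate
17 | (5R)-5-(2-hydroperoxy-2-methoxy-12-phenyldodecyl)-5-methylfuran-2(5H)-one (both ketal epimers) | COC(CCCCCCCCCCc1ccccc1)(OO)C[C@]1(C)C=CC(=O)O1 | intermediate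
18 | (4aR,7aR)-3-methoxy-4a-methyl-3-(10-phenyldecyl)tetrahydrofuro[3,2-c][1,2]dioxin-6(3H)-one (cis-fused, both C3 epimers) | COC1(CCCCCCCCCCc2ccccc2)C[C@@]2(C)OC(=O)C[C@H]2OO1 | intermediate
19 | (4aR,7aR)-4a-methyl-6-oxo-3-(10-phenyldecyl)-4,4a,7,7a-tetrahydro-6H-furo[3,2-c][1,2]dioxin-2-ium (peroxycarbenium ion) | [O+]1=C(CCCCCCCCCCc2ccccc2)C[C@@]2(C)OC(=O)C[C@H]2O1 | intermediate
20 | (3R,4aR,7aR)-3,4a-dimethyl-3-(10-phenyldecyl)tetrahydrofuro[3,2-c][1,2]dioxin-6(3H)-one | C[C@@]1(CCCCCCCCCCc2ccccc2)C[C@@]2(C)OC(=O)C[C@H]2OO1 | target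

**Total step count:** 7. **Longest linear sequence:** 6 (steps 2, 3, 4, 5, 6, 7).

**Three steps most likely to fail**

Step 7 (the new step). Possible failure modes:
- ionisation of the ring C3–O2 bond instead of the exocyclic C3–OMe bond;
- attack of AlMe3 on the O–O bond;
- proton loss from 19 to give a vinyl peroxide;
- weak facial selectivity.

The fallback uses known chemistry and sets out from 15. Mukaiyama–Isayama hydroperoxysilylation (Co(thd)2 cat., O2, Et3SiH, ClCH2CH2Cl, rt) gives (5R)-5-methyl-5-[2-methyl-12-phenyl-2-(triethylsilylperoxy)dodecyl]furan-2(5H)-one F1 as roughly 1:1 epimers. Bu4NF/AcOH in THF then frees (5R)-5-(2-hydroperoxy-2-methyl-12-phenyldodecyl)-5-methylfuran-2(5H)-one F2. Et2NH in CF3CH2OH closes the ring by peroxy-Michael addition to 20 together with its C3 epimer (3S,4aR,7aR)-3,4a-dimethyl-3-(10-phenyldecyl)tetrahydrofuro[3,2-c][1,2]dioxin-6(3H)-one F3, which is removed by chromatography. The fallback returns to the route at 20 and costs about half the material.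

Step 6. Possible failure modes:
- cycloreversion the wrong way, to ketone plus formaldehyde oxide;
- loss of the amine catalyst to residual formaldehyde;
- some ozone attack on the butenolide.

The fallback sets out from 15. Ozonolysis with Me2S work-up gives (5R)-5-methyl-5-(2-oxo-12-phenyldodecyl)furan-2(5H)-one F4. Acid-catalysed perketalisation of the ketone (urea–hydrogen peroxide, TsOH cat., MeOH) then forms the C3–O2 bond and returns to the route at 17. Here 17 is purified on silica before the Et2NH/CF3CH2OH cyclisation to 18.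

Step 5. Possible failure modes:
- the aluminium lactolate is reluctant to open in the one-pot olefination;
- the Z:E ratio at the hindered aldehyde is poor.

The fallback sets out from 11 and builds the butenolide by metathesis instead of olefination.
- i-Bu2AlH with aqueous work-up gives (2S,5R)-2-tert-butyl-5-methyl-5-(2-methylidene-12-phenyldodecyl)-1,3-dioxolan-4-ol F5.
- Wittig methylenation (Ph3P=CH2, THF) gives (3R)-3-methyl-5-methylidene-15-phenylpentadec-1-en-3-ol F6.
- Acryloyl chloride, i-Pr2NEt and DMAP give (3R)-3-methyl-5-methylidene-15-phenylpentadec-1-en-3-yl acrylate F7.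
- Ring-closing metathesis with the second-generation Grubbs catalyst (CH2Cl2, reflux) returns to the route at 15.

**Further compounds**
F1 | step 7 | (5R)-5-methyl-5-[2-methyl-12-phenyl-2-(triethylsilylperoxy)dodecyl]furan-2(5H)-one (both epimers) | CC[Si](CC)(CC)OOC(C)(CCCCCCCCCCc1ccccc1)C[C@]1(C)C=CC(=O)O1
F2 | step 7 | (5R)-5-(2-hydroperoxy-2-methyl-12-phenyldodecyl)-5-methylfuran-2(5H)-one (both epimers) | CC(CCCCCCCCCCc1ccccc1)(OO)C[C@]1(C)C=CC(=O)O1
F3 | step 7 | (3S,4aR,7aR)-3,4a-dimethyl-3-(10-phenyldecyl)tetrahydrofuro[3,2-c][1,2]dioxin-6(3H)-one | C[C@]1(CCCCCCCCCCc2ccccc2)C[C@@]2(C)OC(=O)C[C@H]2OO1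
F4 | step 6 | (5R)-5-methyl-5-(2-oxo-12-phenyldodecyl)furan-2(5H)-one | O=C(CCCCCCCCCCc1ccccc1)C[C@]1(C)C=CC(=O)O1
F5 | step 5 | (2S,5R)-2-tert-butyl-5-methyl-5-(2-methylidene-12-phenyldodecyl)-1,3-dioxolan-4-ol (C4 epimers) | C=C(CCCCCCCCCCc1ccccc1)C[C@@]1(C)O[C@H](C(C)(C)C)OC1O
F6 | step 5 | (3R)-3-methyl-5-methylidene-15-phenylpentadec-1-en-3-ol | C=C[C@](C)(O)CC(=C)CCCCCCCCCCc1ccccc1
F7 | step 5 | (3R)-3-methyl-5-methylidene-15-phenylpentadec-1-en-3-yl acrylate | C=C[C@](C)(OC(=O)C=C)CC(=C)CCCCCCCCCCc1ccccc1
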